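Amber and violet each hold c_Q = 0.40 M under held J, with Q as the limiting reagent, and the two flasks part at 50 h. G forms from Q and then goes on to D.

the same everywhere: J 89 mM (held)
- dusk: Q 0.20 M; temperature 65 °C; run made earlier
- autumn: Q 0.80 M; temperature 85 °C; run made earlier
- amber: Q 0.40 M; at 70 °C until 50 h, from then on at 100 °C; time 4.0 d
- violet: Q 0.40 M; at 70 °C throughout; time 4.0 d

dusk run (percent of the Q charged)

| time / d | G / % | D / % |
|---|---|---|
| 0.250 | 51.5 | 0 |
| 0.417 | 73.9 | 0 |
| 0.625 | 90.7 | 4.4 |
| 1.25 | 92.4 | 5.9 |
| 2.08 | 85.5 | 14.4 |
| 3.00 | 78.2 | 21.0 |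

autumn run (percent of the Q charged)

| time / h | G / % | D / % |
|---|---|---|
| 3.00 | 11.7 | 0 |
| 5.00 | 17.5 | 2.3 |
| 8.00 | 25.4 | 5.3 |
| 15.0 | 40.2 | 14.4 |
| 25.0 | 49.4 | 37.9 |
| 30.0 | 48.8 | 48.3 |

(scatter of a reading: 1 percentage point)

- the flask that ends with the higher share of G in all that became G or D, or "neither" when 2 percentage points or less lies between them (amber / violet / neither)
- share of G in all that became G or D, amber
- share of G in all that became G or D, violet

- the earlier runs were read with a standard deviation of 1 percentage point
- at the start none of J is in solution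

In dusk, with G + D already at 98.3%, G falls from 92.4% to 78.2% between 1.25 d and 3.00 d, which reads as a first-order constant of 0.0953 d⁻¹ at 65 °C. In autumn, D gains 34 percentage points from 15.0 h to 30.0 h while G reads between 40.2% and 49.4%, which, taken at the upper figure, reads as 1.10 d⁻¹ at 85 °C. With ln k taken as straight in temperature, the loss constant of G, the fraction of G turning to D per day, is 0.176 d⁻¹ at 70 °C and 6.86 d⁻¹ at 100 °C.

Autumn's early pace, 0.699 M d⁻¹, comes from a hotter flask with another charge, but taken over as a rough figure it gives this Q a span of about 0.572 d, so that at a steady pace G is born on average at about 0.286 d. That is shorter than the flask's time, so the share of G is roughly e to the minus sum of k times the time G lives: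

| Flask | time at 70 °C | time at 100 °C | exponent | share of G |
|---|---|---|---|---|
| violet | 3.71 d | none | 0.652 | 52.1% |
| amber | 1.80 d | 1.92 d | 13.5 | <0.001% |

Turned round, this reckoning brings amber within 2 points of violet if the ratio of the constants at 100 °C and 70 °C lies near one, against 39.0 here. With amber's share near nil, it also does so if violet's exponent reaches 3.91, against 0.652 here.

The forecast, reckoned apart and with figures that differ from the table above, said violet, with 0.1% for amber and 54% for violet, on the reading that “D grows in proportion to G”. The simulation gives violet, with 0% for amber and 55.3% for violet.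

    J ⇌ X, rate k1*(csat - [X]) (kL = 0.380 h⁻¹)
    Q + X → G (k = 7.00 M⁻¹ h⁻¹, Ea = 59.0 kJ mol⁻¹)
    X → L (k = 0.170 h⁻¹, Ea = 113 kJ mol⁻¹)
    G → D (k = 0.00680 h⁻¹, Ea = 130 kJ mol⁻¹)
    (constants at 70 °C)

In violet, Q + X made G while Q lasted and G passed to D alongside, so that at 2.00 d Q stood at 0%, G at 76.7% and D at 23.3%; G went on falling to 55.3% at 4.00 d, where the loss constant applied to the G of 2.00 d gives 53.9%. Amber followed the same course to G 75.6% at 2.08 d, and after the change to 100 °C its G fell to 0% and its D rose to >99.9% by 4.00 d.

Violet read at 6.0 d takes the exponent 1.01, a share of 36.6%. The computed flask stands at 39.9%.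

Readings and results were computed from invented constants; scatter was added.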